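## Retrosynthetic overview

- 22 ⇐ desilylation ⇐ light-driven acetyl-radical hydroacylation of the 7-methylidene dienone 19 (C18–C19 bond; C7 set by H-atom return anti to the C6 substituent).
- 19 ⇐ Mannich methylenation of 15 ⇐ E-enol senecioate formation from aldehyde 13 ⇐ alcohol 12.
- 12 ⇐ light-driven alkoxy-radical 1,5-HAT/diene hydroalkylation at C5–H of cycloheptenone 10 (quaternary centre; face set by C6).
- 10 (the only ring of the target, closed once by intramolecular Horner–Wadsworth–Emmons olefination) ⇐ hydroformylation of the isopropenyl group and opening of lactone 5 by phosphonate 7.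
- 5 ⇐ (S)-carvone by epoxidation, periodate excision of C2/CH3 (the cyclohexenone ring is cleaved) and reduction/lactonisation; the carvone stereocentre becomes C6.

Assumption: substrates, building blocks, intermediates and products are numbered; simple reagents appear only under Conditions or "Reagents that add atoms".

Atom labels used below are those of the target ring: C1 (C=O), C2 (bearing C8H2OH), C3, C4, C5 (quaternary), C6, C7; C16/C17 are the enol ester carbons, C18–C20 the 2-oxopropyl group.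

## Route

Step 1
Reactants: 1 (S)-(+)-carvone
Product: 2 (1S,4S,6S)-1-methyl-4-(prop-1-en-2-yl)-7-oxabicyclo[4.1.0]heptan-2-one
Conditions: 30% H2O2, NaOH (cat.), MeOH, 0 °C
Reagents that add atoms: hydrogen peroxide, OO
Why: Weitz–Scheffer nucleophilic epoxidation touches only the electron-poor enone C=C (the isopropenyl group is inert) and hydroperoxide adds anti to the ring substituent; the two new centres are erased in step 2.

Step 2
Reactants: 2 (1S,4S,6S)-1-methyl-4-(prop-1-en-2-yl)-7-oxabicyclo[4.1.0]heptan-2-one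
Product: 5 (4S)-4-(prop-1-en-2-yl)oxan-2-one, via acid aldehyde 3 (not isolated), via hydroxy acid 4 (not isolated)
Conditions: H5IO6 (2.5 equiv), THF/H2O, rt; extractive work-up; NaBH4, MeOH, 0 °C; then 1 M HCl, CH2Cl2, rt
Reagents that add atoms: water, O
Why: periodic acid hydrolyses the epoxy ketone and cleaves the resulting glycol and 1,2-dione (Malaprade cleavage) so that C2 and its methyl leave as acetic acid, NaBH4 then reduces only the aldehyde of 3 and the 5-hydroxy acid 4 lactonises on acidification; the bought stereocentre is not touched.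

Step 3
Reactants: 6 diethyl (2-hydroxyethyl)phosphonate
Product: 7 diethyl (2-{[tert-butyl(dimethyl)silyl]oxy}ethyl)phosphonate
Conditions: TBSCl, imidazole, DMF, rt
Reagents that add atoms: tert-butyldimethylsilyl chloride, CC(C)(C)[Si](C)(C)Cl
Why: standard imidazole-promoted O-silylation of the primary alcohol.

Step 4
Reactants: 5 (4S)-4-(prop-1-en-2-yl)oxan-2-one; 7 diethyl (2-{[tert-butyl(dimethyl)silyl]oxy}ethyl)phosphonate
Product: 8 diethyl [(5S)-1-{[tert-butyl(dimethyl)silyl]oxy}-7-hydroxy-3-oxo-5-(prop-1-en-2-yl)heptan-2-yl]phosphonate (C2 epimers)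
Conditions: 7 (2.2 equiv), n-BuLi (2.2 equiv), THF, −78 °C; then 5, −78 to −40 °C; AcOH
Reagents that add atoms: none
Why: Claisen-type C-acylation of the α-lithiated phosphonate by the lactone gives the β-ketophosphonate and frees the primary alcohol, the second equivalent of anion deprotonating the product so that no double addition occurs (the new C2 centre is lost in step 6).

Step 5
Reactants: 8 diethyl [(5S)-1-{[tert-butyl(dimethyl)silyl]oxy}-7-hydroxy-3-oxo-5-(prop-1-en-2-yl)heptan-2-yl]phosphonate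
Product: 9 diethyl [(5S)-1-{[tert-butyl(dimethyl)silyl]oxy}-5-(2-hydroxyethyl)-6-methyl-3,8-dioxooctan-2-yl]phosphonate (epimers at C2 and C6)
Conditions: Rh(acac)(CO)2 (1 mol%), tris(2,4-di-tert-butylphenyl) phosphite (4 mol%), CO/H2 (1:1, 20 bar), toluene, 80 °C
Reagents that add atoms: carbon monoxide, [C-]#[O+]
Why: rhodium-catalysed hydroformylation of the only alkene; a 1,1-disubstituted alkene takes the formyl group at the terminal carbon only (Keulemans rule), and the new C–H centre (future C5) forms as both epimers, which converge in step 7.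

Step 6
Reactants: 9 diethyl [(5S)-1-{[tert-butyl(dimethyl)silyl]oxy}-5-(2-hydroxyethyl)-6-methyl-3,8-dioxooctan-2-yl]phosphonate
Product: 10 (6S)-2-({[tert-butyl(dimethyl)silyl]oxy}methyl)-6-(2-hydroxyethyl)-5-methylcyclohept-2-en-1-one (C5 epimers)
Conditions: K2CO3, 18-crown-6, toluene (0.002 M), 70 °C
Reagents that add atoms: none
Why: intramolecular Horner–Wadsworth–Emmons olefination at high dilution closes the seven-membered ring and delivers the 2-substituted enone (C2=C3, C8 already in place) in one operation.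

Step 7
Reactants: 10 (6S)-2-({[tert-butyl(dimethyl)silyl]oxy}methyl)-6-(2-hydroxyethyl)-5-methylcyclohept-2-en-1-one; 11 4-methylpenta-1,3-diene
Product: 12 (5S,6S)-2-({[tert-butyl(dimethyl)silyl]oxy}methyl)-6-(2-hydroxyethyl)-5-methyl-5-(4-methylpent-3-en-1-yl)cyclohept-2-en-1-one
Conditions: CeCl3 (10 mol%), n-Bu4NCl (20 mol%), 9,10-diphenylanthracene (5 mol%), 2,4,6-triisopropylbenzenethiol (20 mol%), 11 (5 equiv), MeCN, 400 nm LEDs, rt
Reagents that add atoms: none
Why: Proposed new method: alkoxy-radical-relayed δ-C(sp3)–H hydroalkylation of a 1,3-diene — LMCT photolysis of the tetravalent cerium alkoxide of the side-chain alcohol gives an O-radical that abstracts the tertiary C5–H through a six-membered 1,5-HAT transition state (both C5 epimers of 10 give the same planar radical), the nucleophilic tertiary radical adds to the CH2 terminus of 11 on the ring face anti to the C6 side chain (sets the quaternary centre, new chain trans to the side chain), the allyl radical takes H from the hindered thiol at its less substituted end to leave the trisubstituted alkene, and the thiyl radical is reduced by excited 9,10-diphenylanthracene whose radical cation returns trivalent cerium to the tetravalent state; closest known chemistry is the cerium-photocatalysed δ-C–H functionalisation of free alkanols combined with thiol-co-catalysed radical hydrofunctionalisation (Giese-type addition).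

Step 8
Reactants: 12 (5S,6S)-2-({[tert-butyl(dimethyl)silyl]oxy}methyl)-6-(2-hydroxyethyl)-5-methyl-5-(4-methylpent-3-en-1-yl)cyclohept-2-en-1-one
Product: 13 2-[(1S,2S)-5-({[tert-butyl(dimethyl)silyl]oxy}methyl)-2-methyl-2-(4-methylpent-3-en-1-yl)-6-oxocyclohept-4-en-1-yl]acetaldehyde
Conditions: PhI(OAc)2 (1.1 equiv), TEMPO (10 mol%), CH2Cl2, rt
Reagents that add atoms: none
Why: oxoammonium (TEMPO) oxidation is selective for the primary alcohol and leaves the enone, the alkenes and the silyl ether untouched.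

Step 9
Reactants: 13 2-[(1S,2S)-5-({[tert-butyl(dimethyl)silyl]oxy}methyl)-2-methyl-2-(4-methylpent-3-en-1-yl)-6-oxocyclohept-4-en-1-yl]acetaldehyde; 14 3-methylbut-2-enoyl chloride
Product: 15 (E)-2-[(1R,2S)-5-({[tert-butyl(dimethyl)silyl]oxy}methyl)-2-methyl-2-(4-methylpent-3-en-1-yl)-6-oxocyclohept-4-en-1-yl]ethenyl 3-methylbut-2-enoate
Conditions: 14 (1.5 equiv), Et3N, DMAP (20 mol%), CH2Cl2, 0 °C to rt
Reagents that add atoms: none
Why: amine-promoted enolisation and O-acylation of the aldehyde (the ketone is far less prone), the E enol ester being favoured because the Z isomer would press the acyloxy group against the ring carbon next to the quaternary centre; C7 is still CH2, so nothing can epimerise.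

Step 10
Reactants: 15 (E)-2-[(1R,2S)-5-({[tert-butyl(dimethyl)silyl]oxy}methyl)-2-methyl-2-(4-methylpent-3-en-1-yl)-6-oxocyclohept-4-en-1-yl]ethenyl 3-methylbut-2-enoate
Product: 19 (E)-2-[(1R,2S)-5-({[tert-butyl(dimethyl)silyl]oxy}methyl)-2-methyl-7-methylidene-2-(4-methylpent-3-en-1-yl)-6-oxocyclohept-4-en-1-yl]ethenyl 3-methylbut-2-enoate, via silyl dienol ether 16 (not isolated), via Mannich base 17 (not isolated), via methiodide 18 (not isolated)
Conditions: TMSOTf, Et3N, CH2Cl2, −78 °C; CH2=NMe2+ I−, −78 to 0 °C; MeI, rt; NaHCO3 aq.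
Reagents that add atoms: N,N-dimethylmethyleneiminium iodide (Eschenmoser's salt), C=[N+](C)C.[I-]
Why: Mannich methylenation — soft enolisation at C7 (the only enolisable α-position), alkylation of the silyl dienol ether by the iminium salt, quaternisation and E1cB loss of trimethylamine give the exocyclic enone under conditions mild enough for the enol ester.

Step 11
Reactants: 19 (E)-2-[(1R,2S)-5-({[tert-butyl(dimethyl)silyl]oxy}methyl)-2-methyl-7-methylidene-2-(4-methylpent-3-en-1-yl)-6-oxocyclohept-4-en-1-yl]ethenyl 3-methylbut-2-enoate; 20 acetaldehyde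
Product: 21 (E)-2-[(1S,2S,7R)-5-({[tert-butyl(dimethyl)silyl]oxy}methyl)-2-methyl-2-(4-methylpent-3-en-1-yl)-6-oxo-7-(2-oxopropyl)cyclohept-4-en-1-yl]ethenyl 3-methylbut-2-enoate
Conditions: (n-Bu4N)4[W10O32] (2 mol%), 20 (10 equiv), MeCN, 390 nm LEDs, rt
Reagents that add atoms: none
Why: decatungstate-photocatalysed hydroacylation (acyl-radical Giese addition) — the excited cluster abstracts the formyl H of acetaldehyde, the nucleophilic acetyl radical adds to the unhindered exocyclic CH2, and the reduced cluster returns H to the C7 radical from the face anti to the C6 substituent, giving the 6,7-cis product kinetically under neutral conditions.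

Step 12
Reactants: 21 (E)-2-[(1S,2S,7R)-5-({[tert-butyl(dimethyl)silyl]oxy}methyl)-2-methyl-2-(4-methylpent-3-en-1-yl)-6-oxo-7-(2-oxopropyl)cyclohept-4-en-1-yl]ethenyl 3-methylbut-2-enoate
Product: 22 (E)-2-[(1S,2S,7R)-5-(hydroxymethyl)-2-methyl-2-(4-methylpent-3-en-1-yl)-6-oxo-7-(2-oxopropyl)cyclohept-4-en-1-yl]ethenyl 3-methylbut-2-enoate
Conditions: HF·pyridine, pyridine, THF, 0 °C
Reagents that add atoms: none
Why: buffered fluoride desilylation of the primary silyl ether; neither the enol ester nor the epimerisable C7 centre is affected at 0 °C.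

## Compound list

1 | (S)-(+)-carvone, (5S)-2-methyl-5-(prop-1-en-2-yl)cyclohex-2-en-1-one | CC1=CC[C@@H](CC1=O)C(C)=C | starting material
2 | (1S,4S,6S)-1-methyl-4-(prop-1-en-2-yl)-7-oxabicyclo[4.1.0]heptan-2-one | O=C1C[C@@H](C(C)=C)C[C@@H]2O[C@]12C | intermediate
3 | (3S)-5-oxo-3-(prop-1-en-2-yl)pentanoic acid | OC(=O)C[C@@H](C(C)=C)CC=O | intermediate (not isolated)
4 | (3S)-5-hydroxy-3-(prop-1-en-2-yl)pentanoic acid | OC(=O)C[C@@H](C(C)=C)CCO | intermediate (not isolated)
5 | (4S)-4-(prop-1-en-2-yl)oxan-2-one | C=C(C)[C@H]1CCOC(=O)C1 | intermediate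
6 | diethyl (2-hydroxyethyl)phosphonate | CCOP(=O)(CCO)OCC | starting material
7 | diethyl (2-{[tert-butyl(dimethyl)silyl]oxy}ethyl)phosphonate | CCOP(=O)(CCO[Si](C)(C)C(C)(C)C)OCC | intermediate
8 | diethyl [(5S)-1-{[tert-butyl(dimethyl)silyl]oxy}-7-hydroxy-3-oxo-5-(prop-1-en-2-yl)heptan-2-yl]phosphonate (C2 epimers) | OCC[C@H](C(C)=C)CC(=O)C(CO[Si](C)(C)C(C)(C)C)P(=O)(OCC)OCC | intermediate
9 | diethyl [(5S)-1-{[tert-butyl(dimethyl)silyl]oxy}-5-(2-hydroxyethyl)-6-methyl-3,8-dioxooctan-2-yl]phosphonate (epimers at C2 and C6) | O=CCC(C)[C@@H](CCO)CC(=O)C(CO[Si](C)(C)C(C)(C)C)P(=O)(OCC)OCC | intermediate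
10 | (6S)-2-({[tert-butyl(dimethyl)silyl]oxy}methyl)-6-(2-hydroxyethyl)-5-methylcyclohept-2-en-1-one (C5 epimers) | O=C1C[C@H](CCO)C(C)CC=C1CO[Si](C)(C)C(C)(C)C | intermediate
11 | 4-methylpenta-1,3-diene | C=CC=C(C)C | starting material
12 | (5S,6S)-2-({[tert-butyl(dimethyl)silyl]oxy}methyl)-6-(2-hydroxyethyl)-5-methyl-5-(4-methylpent-3-en-1-yl)cyclohept-2-en-1-one | O=C1C[C@H](CCO)[C@@](C)(CCC=C(C)C)CC=C1CO[Si](C)(C)C(C)(C)C | intermediate
13 | 2-[(1S,2S)-5-({[tert-butyl(dimethyl)silyl]oxy}methyl)-2-methyl-2-(4-methylpent-3-en-1-yl)-6-oxocyclohept-4-en-1-yl]acetaldehyde | O=C1C[C@H](CC=O)[C@@](C)(CCC=C(C)C)CC=C1CO[Si](C)(C)C(C)(C)C | intermediate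
14 | 3-methylbut-2-enoyl chloride | CC(C)=CC(Cl)=O | starting material
15 | (E)-2-[(1R,2S)-5-({[tert-butyl(dimethyl)silyl]oxy}methyl)-2-methyl-2-(4-methylpent-3-en-1-yl)-6-oxocyclohept-4-en-1-yl]ethenyl 3-methylbut-2-enoate | O=C1C[C@H](/C=C/OC(=O)C=C(C)C)[C@@](C)(CCC=C(C)C)CC=C1CO[Si](C)(C)C(C)(C)C | intermediate
16 | (E)-2-[(1S,2S)-5-({[tert-butyl(dimethyl)silyl]oxy}methyl)-2-methyl-2-(4-methylpent-3-en-1-yl)-6-[(trimethylsilyl)oxy]cyclohepta-4,6-dien-1-yl]ethenyl 3-methylbut-2-enoate | C[Si](C)(C)OC1=C[C@H](/C=C/OC(=O)C=C(C)C)[C@@](C)(CCC=C(C)C)CC=C1CO[Si](C)(C)C(C)(C)C | intermediate (not isolated)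
17 | (E)-2-[(1S,2S)-5-({[tert-butyl(dimethyl)silyl]oxy}methyl)-7-[(dimethylamino)methyl]-2-methyl-2-(4-methylpent-3-en-1-yl)-6-oxocyclohept-4-en-1-yl]ethenyl 3-methylbut-2-enoate (C7 epimers) | O=C1C(CN(C)C)[C@H](/C=C/OC(=O)C=C(C)C)[C@@](C)(CCC=C(C)C)CC=C1CO[Si](C)(C)C(C)(C)C | intermediate (not isolated)
18 | trimethylammonium iodide (methiodide) of 17 | O=C1C(C[N+](C)(C)C)[C@H](/C=C/OC(=O)C=C(C)C)[C@@](C)(CCC=C(C)C)CC=C1CO[Si](C)(C)C(C)(C)C.[I-] | intermediate (not isolated)
19 | (E)-2-[(1R,2S)-5-({[tert-butyl(dimethyl)silyl]oxy}methyl)-2-methyl-7-methylidene-2-(4-methylpent-3-en-1-yl)-6-oxocyclohept-4-en-1-yl]ethenyl 3-methylbut-2-enoate | O=C1C(=C)[C@H](/C=C/OC(=O)C=C(C)C)[C@@](C)(CCC=C(C)C)CC=C1CO[Si](C)(C)C(C)(C)C | intermediate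
20 | acetaldehyde | CC=O | starting material
21 | (E)-2-[(1S,2S,7R)-5-({[tert-butyl(dimethyl)silyl]oxy}methyl)-2-methyl-2-(4-methylpent-3-en-1-yl)-6-oxo-7-(2-oxopropyl)cyclohept-4-en-1-yl]ethenyl 3-methylbut-2-enoate | O=C1[C@H](CC(C)=O)[C@H](/C=C/OC(=O)C=C(C)C)[C@@](C)(CCC=C(C)C)CC=C1CO[Si](C)(C)C(C)(C)C | intermediate
22 | (E)-2-[(1S,2S,7R)-5-(hydroxymethyl)-2-methyl-2-(4-methylpent-3-en-1-yl)-6-oxo-7-(2-oxopropyl)cyclohept-4-en-1-yl]ethenyl 3-methylbut-2-enoate (CNP0247522.1) | CC(=O)C[C@H]1C(=O)C(CO)=CC[C@](C)(CCC=C(C)C)[C@H]1/C=C/OC(=O)C=C(C)C | target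

## Step count and risks

Total steps: 12. Longest linear sequence: 11 (steps 1, 2, 4–12 from carvone; step 3 is a one-step side branch).

The three steps most likely to fail:

Step 7 (the proposed new step). The thiol may be used up by radical hydrothiolation of the diene, premature H-transfer merely returns 10, and the facial selectivity at the tertiary radical may be only moderate. The fallback uses known chemistry and sets out from 10. Mitsunobu reaction with N-hydroxyphthalimide (PPh3, DIAD) gives the N-phthalimidoyl ether F1. Photoreductive N–O cleavage (fac-Ir(ppy)3, Hantzsch ester, blue LEDs) in the presence of acrolein then runs the established alkoxy-radical 1,5-HAT/Giese sequence and gives the aldehyde F2 with the alcohol restored. Chemoselective Wittig olefination of F2 with Ph3P=C(CH3)2 (isopropyltriphenylphosphonium iodide, n-BuLi, −78 °C) comes back to the route at 12.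

Step 9. The acylation may give an E/Z mixture, and the acid chloride can react partly through its vinylketene. The fallback sets out from 13 and swaps kinetic for thermodynamic control: the aldehyde is acylated without regard to geometry, and the mixture containing the Z enol ester F3 is equilibrated by reversible thiyl-radical addition (PhSSPh 5 mol%, 405 nm LEDs) to the more stable E isomer, returning at 15.

Step 11. Hydrogen return at C7 may be poorly face-selective, and the acetyl radical could also add at C3 or the catalyst could abstract H from the substrate. The fallback sets out from 19 and is ionic: 1,4-addition of [CH2=C(OEt)]2CuLi (from ethyl vinyl ether, t-BuLi and CuI) at −78 °C, then kinetic protonation of the enolate with 2,6-di-tert-butyl-4-methylphenol from the face anti to the C6 substituent, gives the enol ether F4. Hydrolysis with oxalic acid on wet silica returns to the route at 21.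

Further compounds
F1 | step 7 | N-phthalimidoyl ether of alcohol 10, 2-{2-[(1S)-4-({[tert-butyl(dimethyl)silyl]oxy}methyl)-7-methyl-5-oxocyclohept-3-en-1-yl]ethoxy}isoindole-1,3-dione (C7 epimers) | O=C1C[C@H](CCON2C(=O)c3ccccc3C2=O)C(C)CC=C1CO[Si](C)(C)C(C)(C)C
F2 | step 7 | (5S,6S)-2-({[tert-butyl(dimethyl)silyl]oxy}methyl)-6-(2-hydroxyethyl)-5-methyl-5-(3-oxopropyl)cyclohept-2-en-1-one | O=C1C[C@H](CCO)[C@@](C)(CCC=O)CC=C1CO[Si](C)(C)C(C)(C)C
F3 | step 9 | (Z)-2-[(1R,2S)-5-({[tert-butyl(dimethyl)silyl]oxy}methyl)-2-methyl-2-(4-methylpent-3-en-1-yl)-6-oxocyclohept-4-en-1-yl]ethenyl 3-methylbut-2-enoate | O=C1C[C@H](/C=C\OC(=O)C=C(C)C)[C@@](C)(CCC=C(C)C)CC=C1CO[Si](C)(C)C(C)(C)C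
F4 | step 11 | (E)-2-[(1S,2S,7R)-5-({[tert-butyl(dimethyl)silyl]oxy}methyl)-7-(2-ethoxyprop-2-en-1-yl)-2-methyl-2-(4-methylpent-3-en-1-yl)-6-oxocyclohept-4-en-1-yl]ethenyl 3-methylbut-2-enoate | O=C1[C@H](CC(=C)OCC)[C@H](/C=C/OC(=O)C=C(C)C)[C@@](C)(CCC=C(C)C)CC=C1CO[Si](C)(C)C(C)(C)C
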